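Ring C is numbered C1 (quaternary; CH3 and vinyl carbon Ca), C2, C3, C4 (CH3), C5 (=CH) and C6 (H; bonded to C3B of coumarin B, whose lactone carbonyl is C2B). Ca and C6, two of the carbons on C1, can each be drawn as a carbonyl carbon, so a temporary Ca–C2B bond makes C1, Ca, C2B, C3B and C6 a 2-methylcyclopentane-1,3-dione with enantiotopic carbonyls. Proline-catalysed aldol condensation of the achiral triketone 3 closes ring C (C5–C6) and fixes C1 in one operation. The five-membered ring then passes the cis configuration to C6 and is cut to a lactone that becomes coumarin B; Ca is extended to coumarin A by phosphonate olefination.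

Key step: step 2

Remark on the chemistry: the target is (1R,6R) in ring C numbering with Ca and C3B cis, and the geometry of the (7aS)-enedione matches C1. The descriptor at C1 switches from S to R in step 20 only because the CIP rank of Ca drops below that of C6. Cutting the α-hydroxy ketone directly would leave Ca at the acid level and C2B at the aldehyde level, the reverse of what is needed, so the route goes through diol 16 and lactone 17. Compounds 18 and 27 are taken as purchasable.

Step 1
Reactants: 1 2-methylcyclopentane-1,3-dione; 2 methyl vinyl ketone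
Product: 3 2-methyl-2-(3-oxobutyl)cyclopentane-1,3-dione
Conditions: H2O, AcOH (cat.), 70 °C
Reagents that add atoms: none
Why: Michael addition of the acidic cyclic 1,3-dione to the unhindered enone alkylates the carbon between the two carbonyls and should give the achiral triketone without any stereochemical issue.

Step 2
Reactants: 3 2-methyl-2-(3-oxobutyl)cyclopentane-1,3-dione
Product: 5 (S)-7a-methyl-2,3,7,7a-tetrahydro-1H-indene-1,5(6H)-dione, via cis-fused ketol 4 (not isolated)
Conditions: (S)-proline (3 mol %), DMF, 16 °C; then H2SO4 (cat.), DMF, 95 °C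
Reagents that add atoms: none
Why: (S)-Proline forms an enamine with the side-chain methyl ketone, and its terminal carbon (C5) attacks one of the two enantiotopic ring carbonyls (the one that becomes C6) in a 6-(enolendo)-exo-trig aldol closure that creates the C5–C6 bond and ring C; hydrolysis gives ketol 4, which sulfuric acid dehydrates to the C5=C6 enone. This is the Hajos–Parrish (Eder–Sauer–Wiechert) proline-catalysed intramolecular aldol condensation, run here on its classical substrate. C1 is prochiral in 3 and becomes stereogenic when the two carbonyls are told apart: the proline carboxylic acid hydrogen-bonds to the carbonyl under attack in a chair-like transition state, so the catalyst alone controls the configuration, and the (S)-catalyst should give the (7aS)-enedione, in which Ca and the methyl group are arranged as required at C1 of the target. The only selectivity needed is between the enantiotopic carbonyls; regiochemistry is not at issue, because the alternative enamine (toward C3) could only close a four-membered ring. The product cannot racemise, since C1 is quaternary.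

Step 3
Reactants: 5 (S)-7a-methyl-2,3,7,7a-tetrahydro-1H-indene-1,5(6H)-dione
Product: 6 (7a'S)-7a'-methyl-2',3',7',7a'-tetrahydrospiro[1,3-dioxolane-2,1'-inden]-5'(6'H)-one
Conditions: 2-ethyl-2-methyl-1,3-dioxolane (solvent), ethylene glycol (cat.), p-TsOH·H2O (cat.), rt
Reagents that add atoms: 2-ethyl-2-methyl-1,3-dioxolane, CCC1(C)OCCO1
Why: Acid-catalysed transketalisation at room temperature should mask the saturated Ca ketone selectively, because the C4 carbonyl is deactivated by conjugation, and the quaternary C1 is not affected.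

Step 4
Reactants: 6 (7a'S)-7a'-methyl-2',3',7',7a'-tetrahydrospiro[1,3-dioxolane-2,1'-inden]-5'(6'H)-one
Product: 7 dimethyl(phenyl){[(3a'R,7a'S)-7a'-methyl-2',3',3a',6',7',7a'-hexahydrospiro[1,3-dioxolane-2,1'-inden]-5'-yl]oxy}silane (cis-fused)
Conditions: [(Ph3P)CuH]6 (2 mol %), PhMe2SiH (1.5 equiv), toluene, rt
Reagents that add atoms: dimethylphenylsilane, C[SiH](C)c1ccccc1
Why: Copper hydride conjugate hydrosilylation adds hydride to C6 and the silane traps the copper enolate as the C4–C5 silyl enol ether regiospecifically; hydride is expected to enter axially on the face of the angular methyl, as cuprates and hydrogen do with this hydrindenone, so C6–H ends cis to the C1 methyl and C3B cis to Ca.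

Step 5
Reactants: 7 dimethyl(phenyl)silyl enol ether from step 4
Product: 9 (3a'R,7a'S)-7a'-methyl-2',3',3a',6',7',7a'-hexahydrospiro[1,3-dioxolane-2,1'-inden]-5'-yl trifluoromethanesulfonate, via lithium enolate 8 (not isolated)
Conditions: MeLi, THF, 0 °C; then PhNTf2, −78 °C → rt; aq. NH4Cl
Reagents that add atoms: N-phenylbis(trifluoromethanesulfonimide), O=S(=O)(N(c1ccccc1)S(=O)(=O)C(F)(F)F)C(F)(F)F
Why: Methyllithium cleaves the O–Si bond to give the regiodefined lithium enolate without proton transfer, and O-triflation with the triflimide (standard enolate triflation) should fix the double bond at C4=C5.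

Step 6
Reactants: 9 enol triflate from step 5
Product: 10 (3a'R,7a'S)-5',7a'-dimethyl-2',3',3a',6',7',7a'-hexahydrospiro[1,3-dioxolane-2,1'-indene]
Conditions: Fe(acac)3 (5 mol %), MeMgBr, THF/NMP, −30 → 0 °C
Reagents that add atoms: methylmagnesium bromide, C[Mg]Br
Why: Fe(acac)3-catalysed Kumada-type coupling of alkenyl triflates with methyl Grignard reagent replaces the triflate by methyl with the double bond held in place, and the ketal is inert to the Grignard reagent.

Step 7
Reactants: 10 methyl alkene ketal from step 6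
Product: 11 (3aR,7aS)-5,7a-dimethyl-2,3,3a,6,7,7a-hexahydro-1H-inden-1-one
Conditions: 1 M HCl, THF, rt
Reagents that add atoms: water, O
Why: Mild aqueous acid hydrolyses the dioxolane to the Ca ketone, the trisubstituted alkene should not be protonated under these conditions, and neither C1 (quaternary) nor C6 (beta to the carbonyl) can epimerise.

Step 8
Reactants: 11 (3aR,7aS)-5,7a-dimethyl-2,3,3a,6,7,7a-hexahydro-1H-inden-1-one
Product: 13 (3aR,7aS)-2-hydroxy-5,7a-dimethyl-2,3,3a,6,7,7a-hexahydro-1H-inden-1-one (C2 epimers), via potassium enolate 12 (not isolated)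
Conditions: KN(SiMe3)2, THF, −78 °C; then 2-(benzenesulfonyl)-3-phenyloxaziridine, −78 °C; aq. NH4Cl
Reagents that add atoms: 2-(benzenesulfonyl)-3-phenyloxaziridine, O=S(=O)(N1OC1c1ccccc1)c1ccccc1
Why: The Ca ketone can enolise only toward C2B because C1 is quaternary, and Davis hydroxylation of the potassium enolate leaves the isolated alkene untouched; the new carbinol configuration is irrelevant because it is destroyed in step 10.

Step 9
Reactants: 13 α-hydroxy ketone from step 8
Product: 14 (3aR,7aS)-5,7a-dimethyl-2,3,3a,6,7,7a-hexahydro-1H-indene-1,2-diol (mixture at C1 and C2)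
Conditions: NaBH4, MeOH, 0 °C
Reagents that add atoms: none
Why: Borohydride reduction of the ketone gives the vicinal diol required for glycol cleavage, and the configurations of the two carbinol carbons are inconsequential.

Step 10
Reactants: 14 vicinal diol from step 9
Product: 16 2-[(1R,6S)-6-(hydroxymethyl)-3,6-dimethylcyclohex-2-en-1-yl]ethan-1-ol, via dialdehyde 15 (not isolated)
Conditions: NaIO4, THF/H2O (pH 7 buffer), rt; then NaBH4, 0 °C
Reagents that add atoms: none
Why: Periodate glycol cleavage (Malaprade reaction) severs the temporary Ca–C2B bond and reduction in the same flask avoids handling the 1,5-dialdehyde; C1 and C6 are not alpha to an enolisable carbonyl on the ring side and keep their configuration.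

Step 11
Reactants: 16 diol from step 10
Product: 17 (4aR,8aS)-6,8a-dimethyl-1,4,4a,7,8,8a-hexahydro-3H-isochromen-3-one (cis-fused lactone, C2B = carbonyl, Ca = OCH2)
Conditions: TEMPO (2,2,6,6-tetramethylpiperidin-1-oxyl, 20 mol %), PhI(OAc)2 (2.5 equiv), CH2Cl2, rt
Reagents that add atoms: none
Why: The oxoammonium oxidant should attack the unhindered alcohol at C2B much faster than the neopentyl alcohol at Ca, the aldehyde is captured by the Ca hydroxyl as a six-membered lactol (possible because Ca and C3B are cis) and oxidised on to the lactone (oxidative lactonisation of a 1,5-diol), which puts C2B at the carboxyl level and stores Ca as an alkoxy carbon.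

Step 12
Reactants: 18 2,4-dihydroxy-3-methoxybenzaldehyde
Product: 19 2-hydroxy-3-methoxy-4-[(triisopropylsilyl)oxy]benzaldehyde
Conditions: iPr3SiCl (1.05 equiv), imidazole, CH2Cl2, 0 °C
Reagents that add atoms: triisopropylsilyl chloride, CC(C)[Si](Cl)(C(C)C)C(C)C
Why: The 4-hydroxyl is the more acidic and more accessible phenol while the 2-hydroxyl is hydrogen-bonded to the formyl group, so one equivalent of the bulky silyl chloride should silylate O-4 selectively.

Step 13
Reactants: 19 2-hydroxy-3-methoxy-4-[(triisopropylsilyl)oxy]benzaldehyde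
Product: 20 3-methoxy-2-(methoxymethoxy)-4-[(triisopropylsilyl)oxy]benzaldehyde
Conditions: MeOCH2Cl, iPr2NEt, CH2Cl2, 0 °C → rt
Reagents that add atoms: chloromethyl methyl ether, COCCl
Why: O-Alkylation of the remaining phenol with chloromethyl methyl ether and a hindered amine base gives the MOM ether, which blocks O-2 during the enolate addition and can later be removed by acid while the aryl silyl ether stays.

Step 14
Reactants: 17 cis-fused lactone; 20 3-methoxy-2-(methoxymethoxy)-4-[(triisopropylsilyl)oxy]benzaldehyde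
Product: 22 (4aS,8aS)-4-{hydroxy[3-methoxy-2-(methoxymethoxy)-4-(triisopropylsilyloxy)phenyl]methyl}-6,8a-dimethyl-1,4,4a,7,8,8a-hexahydro-3H-isochromen-3-one (mixture at C4 and at the carbinol carbon; ring-fusion geometry as in 17, descriptor change by CIP rank only), via lithium lactone enolate 21 (not isolated)
Conditions: LiN(iPr)2, THF, −78 °C; then 20, −78 °C; aq. NH4Cl
Reagents that add atoms: none
Why: The lactone has a single alpha position (C3B), and aldol addition of its lithium enolate to the non-enolisable aromatic aldehyde forms the C3B–C4B bond; both new stereocenters become sp2 in step 15, so the diastereomer mixture is carried on.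

Step 15
Reactants: 22 aldol adduct from step 14
Product: 25 3-[(1R,6S)-6-(hydroxymethyl)-3,6-dimethylcyclohex-2-en-1-yl]-8-methoxy-7-[(triisopropylsilyl)oxy]-2H-chromen-2-one, via free phenol 23 (not isolated), via hydroxybenzylidene lactone 24 (not isolated)
Conditions: 2 M HCl, MeOH, 50 °C
Reagents that add atoms: none
Why: Acid removes the MOM group, the electron-rich benzylic alcohol dehydrates to the 2-hydroxybenzylidene lactone, and reversible addition at the benzylic carbon equilibrates its geometry so that the phenol can attack the lactone carbonyl (the known rearrangement of 2-hydroxybenzylidene lactones to 3-(hydroxyalkyl)coumarins), which forms coumarin B and releases the Ca hydroxymethyl group while the non-enolisable C6 keeps its configuration.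

Step 16
Reactants: 25 coumarin B alcohol from step 15
Product: 26 (1S,2R)-2-{8-methoxy-2-oxo-7-[(triisopropylsilyl)oxy]-2H-chromen-3-yl}-1,4-dimethylcyclohex-3-ene-1-carbaldehyde
Conditions: Dess–Martin periodinane, NaHCO3, CH2Cl2, 0 °C → rt
Reagents that add atoms: none
Why: Dess–Martin oxidation should convert the neopentyl primary alcohol into the aldehyde without over-oxidation under buffered conditions that spare the coumarin, the aryl silyl ether and the doubly allylic C6–H, and the aldehyde has no alpha hydrogen to epimerise.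

Step 17
Reactants: 19 2-hydroxy-3-methoxy-4-[(triisopropylsilyl)oxy]benzaldehyde; 27 ethyl 2-(triphenylphosphoranylidene)propanoate
Product: 28 8-methoxy-3-methyl-7-[(triisopropylsilyl)oxy]-2H-chromen-2-one
Conditions: PhNEt2, 215 °C
Reagents that add atoms: none
Why: Wittig olefination of the salicylaldehyde with the stabilised α-methyl ylide followed by thermal isomerisation and lactonisation in hot diethylaniline is a standard entry to 3-methylcoumarins; the ylide methyl becomes Cb.

Step 18
Reactants: 28 8-methoxy-3-methyl-7-[(triisopropylsilyl)oxy]-2H-chromen-2-one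
Product: 29 3-(bromomethyl)-8-methoxy-7-[(triisopropylsilyl)oxy]-2H-chromen-2-one
Conditions: NBS, AIBN (2,2'-azobis(2-methylpropionitrile), cat.), PhCF3, 85 °C
Reagents that add atoms: N-bromosuccinimide, O=C1CCC(=O)N1Br
Why: Wohl–Ziegler bromination should functionalise the 3-methyl group, which is allylic to the coumarin C3=C4 bond, by a radical chain in a non-polar solvent that disfavours ionic bromination of the arene.

Step 19
Reactants: 29 3-(bromomethyl)coumarin from step 18
Product: 30 diethyl ({8-methoxy-2-oxo-7-[(triisopropylsilyl)oxy]-2H-chromen-3-yl}methyl)phosphonate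
Conditions: P(OEt)3 (neat), 130 °C
Reagents that add atoms: triethyl phosphite, CCOP(OCC)OCC
Why: Michaelis–Arbuzov reaction of the reactive allylic bromide with triethyl phosphite should give the phosphonate, with bromoethane distilling off.

Step 20
Reactants: 30 coumarin A phosphonate; 26 Ca aldehyde carrying coumarin B
Product: 32 8-methoxy-3-[(E)-2-[(1R,2R)-2-{8-methoxy-2-oxo-7-[(triisopropylsilyl)oxy]-2H-chromen-3-yl}-1,4-dimethylcyclohex-3-en-1-yl]ethenyl]-7-[(triisopropylsilyl)oxy]-2H-chromen-2-one, via sodium phosphonate carbanion 31 (not isolated)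
Conditions: NaH, THF, 0 °C; then 26, 0 °C → rt
Reagents that add atoms: none
Why: Horner–Wadsworth–Emmons olefination: the carbanion, stabilised by the phosphoryl group and the coumarin π system, adds to the non-enolisable Ca aldehyde and loss of diethyl phosphate should give the Ca=Cb alkene as the (E) isomer, favoured by reversible addition and by the bulk of the quaternary C1; no stereocenter is touched.

Step 21
Reactants: 32 bis(triisopropylsilyl) ether from step 20
Product: 33 7-hydroxy-3-[(E)-2-[(1R,2R)-2-(7-hydroxy-8-methoxy-2-oxo-2H-chromen-3-yl)-1,4-dimethylcyclohex-3-en-1-yl]ethenyl]-8-methoxy-2H-chromen-2-one (CNP0264408.1)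
Conditions: Bu4NF, AcOH, THF, 0 °C
Reagents that add atoms: none
Why: Fluoride cleaves both aryl silyl ethers (desilylation driven by Si–F bond formation), and acetic acid buffering keeps the two lactones and the doubly allylic C6–H away from strong base.

Compound list
1 | 2-methylcyclopentane-1,3-dione | CC1C(=O)CCC1=O | starting material
2 | methyl vinyl ketone | C=CC(C)=O | starting material
3 | 2-methyl-2-(3-oxobutyl)cyclopentane-1,3-dione | CC(=O)CCC1(C)C(=O)CCC1=O | intermediate
4 | (3aS,7aS)-3a-hydroxy-7a-methylhexahydro-1H-indene-1,5(4H)-dione (cis-fused ketol) | O=C1CC[C@]2(O)CC(=O)CC[C@]12C | intermediate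
5 | (S)-7a-methyl-2,3,7,7a-tetrahydro-1H-indene-1,5(6H)-dione | O=C1CCC2=CC(=O)CC[C@]12C | intermediate
6 | (7a'S)-7a'-methyl-2',3',7',7a'-tetrahydrospiro[1,3-dioxolane-2,1'-inden]-5'(6'H)-one | C[C@]12CCC(=O)C=C1CCC21OCCO1 | intermediate
7 | dimethyl(phenyl){[(3a'R,7a'S)-7a'-methyl-2',3',3a',6',7',7a'-hexahydrospiro[1,3-dioxolane-2,1'-inden]-5'-yl]oxy}silane | C[C@]12CCC(O[Si](C)(C)c3ccccc3)=C[C@H]1CCC21OCCO1 | intermediate
8 | lithium enolate corresponding to 7 | C[C@]12CCC(O[Li])=C[C@H]1CCC21OCCO1 | intermediate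
9 | (3a'R,7a'S)-7a'-methyl-2',3',3a',6',7',7a'-hexahydrospiro[1,3-dioxolane-2,1'-inden]-5'-yl trifluoromethanesulfonate | C[C@]12CCC(OS(=O)(=O)C(F)(F)F)=C[C@H]1CCC21OCCO1 | intermediate
10 | (3a'R,7a'S)-5',7a'-dimethyl-2',3',3a',6',7',7a'-hexahydrospiro[1,3-dioxolane-2,1'-indene] | C[C@]12CCC(C)=C[C@H]1CCC21OCCO1 | intermediate
11 | (3aR,7aS)-5,7a-dimethyl-2,3,3a,6,7,7a-hexahydro-1H-inden-1-one | C[C@]12CCC(C)=C[C@H]1CCC2=O | intermediate
12 | potassium enolate of 11 | C[C@]12CCC(C)=C[C@H]1CC=C2O[K] | intermediate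
13 | (3aR,7aS)-2-hydroxy-5,7a-dimethyl-2,3,3a,6,7,7a-hexahydro-1H-inden-1-one (C2 epimers) | C[C@]12CCC(C)=C[C@H]1CC(O)C2=O | intermediate
14 | (3aR,7aS)-5,7a-dimethyl-2,3,3a,6,7,7a-hexahydro-1H-indene-1,2-diol (mixture at C1 and C2) | C[C@]12CCC(C)=C[C@H]1CC(O)C2O | intermediate
15 | (1S,2R)-1,4-dimethyl-2-(2-oxoethyl)cyclohex-3-ene-1-carbaldehyde | O=C[C@@]1(C)CCC(C)=C[C@H]1CC=O | intermediate
16 | 2-[(1R,6S)-6-(hydroxymethyl)-3,6-dimethylcyclohex-2-en-1-yl]ethan-1-ol | OC[C@@]1(C)CCC(C)=C[C@H]1CCO | intermediate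
17 | (4aR,8aS)-6,8a-dimethyl-1,4,4a,7,8,8a-hexahydro-3H-isochromen-3-one | O=C1C[C@@H]2C=C(C)CC[C@]2(C)CO1 | intermediate
18 | 2,4-dihydroxy-3-methoxybenzaldehyde | O=Cc1ccc(O)c(OC)c1O | starting material
19 | 2-hydroxy-3-methoxy-4-[(triisopropylsilyl)oxy]benzaldehyde | O=Cc1ccc(O[Si](C(C)C)(C(C)C)C(C)C)c(OC)c1O | intermediate
20 | 3-methoxy-2-(methoxymethoxy)-4-[(triisopropylsilyl)oxy]benzaldehyde | O=Cc1ccc(O[Si](C(C)C)(C(C)C)C(C)C)c(OC)c1OCOC | intermediate
21 | lithium enolate of lactone 17 | [Li]OC1=C[C@@H]2C=C(C)CC[C@]2(C)CO1 | intermediate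
22 | (4aS,8aS)-4-{hydroxy[3-methoxy-2-(methoxymethoxy)-4-(triisopropylsilyloxy)phenyl]methyl}-6,8a-dimethyl-1,4,4a,7,8,8a-hexahydro-3H-isochromen-3-one (mixture at C4 and carbinol carbon) | O=C1OC[C@@]2(C)CCC(C)=C[C@H]2C1C(O)c1ccc(O[Si](C(C)C)(C(C)C)C(C)C)c(OC)c1OCOC | intermediate
23 | free phenol of 22 (MOM group removed) | O=C1OC[C@@]2(C)CCC(C)=C[C@H]2C1C(O)c1ccc(O[Si](C(C)C)(C(C)C)C(C)C)c(OC)c1O | intermediate
24 | 4-(2-hydroxy-3-methoxy-4-triisopropylsilyloxybenzylidene) derivative of lactone 17 (E/Z mixture) | O=C1OC[C@@]2(C)CCC(C)=C[C@H]2C1=Cc1ccc(O[Si](C(C)C)(C(C)C)C(C)C)c(OC)c1O | intermediate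
25 | 3-[(1R,6S)-6-(hydroxymethyl)-3,6-dimethylcyclohex-2-en-1-yl]-8-methoxy-7-[(triisopropylsilyl)oxy]-2H-chromen-2-one | OC[C@@]1(C)CCC(C)=C[C@H]1c1cc2ccc(O[Si](C(C)C)(C(C)C)C(C)C)c(OC)c2oc1=O | intermediate
26 | (1S,2R)-2-{8-methoxy-2-oxo-7-[(triisopropylsilyl)oxy]-2H-chromen-3-yl}-1,4-dimethylcyclohex-3-ene-1-carbaldehyde | O=C[C@@]1(C)CCC(C)=C[C@H]1c1cc2ccc(O[Si](C(C)C)(C(C)C)C(C)C)c(OC)c2oc1=O | intermediate
27 | ethyl 2-(triphenylphosphoranylidene)propanoate | CCOC(=O)C(C)=P(c1ccccc1)(c1ccccc1)c1ccccc1 | starting material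
28 | 8-methoxy-3-methyl-7-[(triisopropylsilyl)oxy]-2H-chromen-2-one | Cc1cc2ccc(O[Si](C(C)C)(C(C)C)C(C)C)c(OC)c2oc1=O | intermediate
29 | 3-(bromomethyl)-8-methoxy-7-[(triisopropylsilyl)oxy]-2H-chromen-2-one | BrCc1cc2ccc(O[Si](C(C)C)(C(C)C)C(C)C)c(OC)c2oc1=O | intermediate
30 | diethyl ({8-methoxy-2-oxo-7-[(triisopropylsilyl)oxy]-2H-chromen-3-yl}methyl)phosphonate | CCOP(=O)(OCC)Cc1cc2ccc(O[Si](C(C)C)(C(C)C)C(C)C)c(OC)c2oc1=O | intermediate
31 | sodium carbanion of phosphonate 30 | CCOP(=O)(OCC)[CH-]c1cc2ccc(O[Si](C(C)C)(C(C)C)C(C)C)c(OC)c2oc1=O.[Na+] | intermediate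
32 | 8-methoxy-3-[(E)-2-[(1R,2R)-2-{8-methoxy-2-oxo-7-[(triisopropylsilyl)oxy]-2H-chromen-3-yl}-1,4-dimethylcyclohex-3-en-1-yl]ethenyl]-7-[(triisopropylsilyl)oxy]-2H-chromen-2-one | COc1c(O[Si](C(C)C)(C(C)C)C(C)C)ccc2cc(/C=C/[C@@]3(C)CCC(C)=C[C@H]3c3cc4ccc(O[Si](C(C)C)(C(C)C)C(C)C)c(OC)c4oc3=O)c(=O)oc12 | intermediate
33 | 7-hydroxy-3-[(E)-2-[(1R,2R)-2-(7-hydroxy-8-methoxy-2-oxo-2H-chromen-3-yl)-1,4-dimethylcyclohex-3-en-1-yl]ethenyl]-8-methoxy-2H-chromen-2-one | COc1c(O)ccc2cc(/C=C/[C@@]3(C)CCC(C)=C[C@H]3c3cc4ccc(O)c(OC)c4oc3=O)c(=O)oc12 | target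

Total step count: 21. Longest linear sequence: 16 steps (steps 1–11, 14, 15, 16, 20, 21).

Steps most likely to fail

Step 4: poor facial selectivity in the hydride delivery to C6, which would erode the cis ring fusion and with it the cis relation of C3B and Ca. Fallback: setting out from 6, the C5=C6 bond would be saturated by heterogeneous hydrogenation (H2, Pd/C, EtOAc), the classical cis-selective reduction of this hydrindenone, to give (3a'R,7a'S)-7a'-methylhexahydrospiro[1,3-dioxolane-2,1'-inden]-5'(4'H)-one F1. Its enolate would then be formed under equilibrating conditions (KH, THF, slight excess of ketone), where cis-fused ketones of this kind enolise toward the ring-fusion carbon, and trapped with PhNTf2; the route is rejoined at triflate 9.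

Step 15: dehydration running ahead of lactone exchange and stalling at the benzylidene geometry that cannot lactonise, or loss of the aryl silyl ether under acid. Fallback: setting out from 17, the C2B carboxyl is attached to the phenol before the C3B–C4B bond is made, so the geometry is built in.
- Saponification (LiOH, THF/H2O) would give lithium 2-[(1R,6S)-6-(hydroxymethyl)-3,6-dimethylcyclohex-2-en-1-yl]acetate F2.
- Silylation of the salt (TBSCl, imidazole, DMF) would give tert-butyldimethylsilyl 2-[(1R,6S)-6-{[tert-butyl(dimethyl)silyl]oxymethyl}-3,6-dimethylcyclohex-2-en-1-yl]acetate F3, and methanolysis of the silyl ester (K2CO3, MeOH) 2-[(1R,6S)-6-{[tert-butyl(dimethyl)silyl]oxymethyl}-3,6-dimethylcyclohex-2-en-1-yl]acetic acid F4.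
- Steglich esterification with phenol 19 (EDC·HCl, DMAP, CH2Cl2) would give 2-formyl-6-methoxy-5-[(triisopropylsilyl)oxy]phenyl 2-[(1R,6S)-6-{[tert-butyl(dimethyl)silyl]oxymethyl}-3,6-dimethylcyclohex-2-en-1-yl]acetate F5.
- Intramolecular aldol condensation of the aryl ester onto the ortho-formyl group (DBU, MeCN, 60 °C) would give 3-[(1R,6S)-6-{[tert-butyl(dimethyl)silyl]oxymethyl}-3,6-dimethylcyclohex-2-en-1-yl]-8-methoxy-7-[(triisopropylsilyl)oxy]-2H-chromen-2-one F6.
- Camphorsulfonic acid in MeOH at 0 °C would remove the alkyl silyl ether only, and the route is rejoined at 25.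

Step 20: sluggish addition of the stabilised, ambident carbanion to the hindered neopentyl aldehyde, with competing attack on a coumarin lactone. Fallback: setting out from 26, Takai–Utimoto boryl olefination (Cl2CHB(pin), CrCl2, LiI, THF, rt) would give 8-methoxy-3-[(1R,6R)-3,6-dimethyl-6-[(E)-2-(4,4,5,5-tetramethyl-1,3,2-dioxaborolan-2-yl)ethenyl]cyclohex-2-en-1-yl]-7-[(triisopropylsilyl)oxy]-2H-chromen-2-one F7. Suzuki–Miyaura coupling (Pd(PPh3)4, K3PO4, dioxane/H2O, 80 °C) with 3-bromo-8-methoxy-7-[(triisopropylsilyl)oxy]-2H-chromen-2-one F8, made from 19 and ethyl bromo(triphenylphosphoranylidene)acetate in hot PhNEt2, rejoins the route at 32. This also makes compounds 28–30 and the radical bromination of step 18 unnecessary.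

Further compounds
F1 | step 4 | (3a'R,7a'S)-7a'-methylhexahydrospiro[1,3-dioxolane-2,1'-inden]-5'(4'H)-one | C[C@]12CCC(=O)C[C@H]1CCC21OCCO1
F2 | step 15 | lithium 2-[(1R,6S)-6-(hydroxymethyl)-3,6-dimethylcyclohex-2-en-1-yl]acetate | OC[C@@]1(C)CCC(C)=C[C@H]1CC(=O)[O-].[Li+]
F3 | step 15 | tert-butyldimethylsilyl 2-[(1R,6S)-6-{[tert-butyl(dimethyl)silyl]oxymethyl}-3,6-dimethylcyclohex-2-en-1-yl]acetate | CC(C)(C)[Si](C)(C)OC[C@@]1(C)CCC(C)=C[C@H]1CC(=O)O[Si](C)(C)C(C)(C)C
F4 | step 15 | 2-[(1R,6S)-6-{[tert-butyl(dimethyl)silyl]oxymethyl}-3,6-dimethylcyclohex-2-en-1-yl]acetic acid | CC(C)(C)[Si](C)(C)OC[C@@]1(C)CCC(C)=C[C@H]1CC(=O)O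
F5 | step 15 | 2-formyl-6-methoxy-5-[(triisopropylsilyl)oxy]phenyl 2-[(1R,6S)-6-{[tert-butyl(dimethyl)silyl]oxymethyl}-3,6-dimethylcyclohex-2-en-1-yl]acetate | CC(C)(C)[Si](C)(C)OC[C@@]1(C)CCC(C)=C[C@H]1CC(=O)Oc1c(C=O)ccc(O[Si](C(C)C)(C(C)C)C(C)C)c1OC
F6 | step 15 | 3-[(1R,6S)-6-{[tert-butyl(dimethyl)silyl]oxymethyl}-3,6-dimethylcyclohex-2-en-1-yl]-8-methoxy-7-[(triisopropylsilyl)oxy]-2H-chromen-2-one | CC(C)(C)[Si](C)(C)OC[C@@]1(C)CCC(C)=C[C@H]1c1cc2ccc(O[Si](C(C)C)(C(C)C)C(C)C)c(OC)c2oc1=O
F7 | step 20 | 8-methoxy-3-[(1R,6R)-3,6-dimethyl-6-[(E)-2-(4,4,5,5-tetramethyl-1,3,2-dioxaborolan-2-yl)ethenyl]cyclohex-2-en-1-yl]-7-[(triisopropylsilyl)oxy]-2H-chromen-2-one | CC1(C)OB(/C=C/[C@@]2(C)CCC(C)=C[C@H]2c2cc3ccc(O[Si](C(C)C)(C(C)C)C(C)C)c(OC)c3oc2=O)OC1(C)C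
F8 | step 20 | 3-bromo-8-methoxy-7-[(triisopropylsilyl)oxy]-2H-chromen-2-one | Brc1cc2ccc(O[Si](C(C)C)(C(C)C)C(C)C)c(OC)c2oc1=O
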